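## Retrosynthetic overview

1. The target is a formal [4+2] dimer of two labda-8(17),12,14-trienes. The alcohol half is cut at C11'–C12' (Suzuki–Miyaura sp3–sp2 coupling of a C11 trifluoroborate). The central cyclohexene is opened at C12–C14' and C15–C15' by a catalytic enantioselective Diels–Alder reaction of the acid-half triene with an acrylimide, whose carbonyl carbon later becomes C13' (alkyne, methylalumination, iodide).
2. The acid-half triene comes from the same C11 trifluoroborate 18 as the alcohol half (C11–C12 Suzuki–Miyaura coupling with a C5 dienyl iodide), so one bench-stable decalin building block, made once, is used twice.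
3. Decalin iodide 10, the precursor of 18, comes from one radical cascade on an acyclic farnesyl acetate epoxide: Cp2TiCl opens the epoxide, ring A closes (C4–C5), then ring B (C9–C10), and the cascade ends in the C8=C17 methylene. The C3 oxygen from the Sharpless epoxidation steers the cascade and is then removed (Barton–McCombie).
4. Enabling feature: in both halves rings A and B are the same head-to-tail farnesyl-type trans-decalin (quaternary C4 with equatorial C18, C10 methyl, 8(17)-methylene, C9–C11 bond, same configuration at C4, C5, C9, C10). The halves differ only in the oxidation level of C18 (CO2H or CH2OH), so one cascade product supplies four of the five rings and eight of the ten stereocentres.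
5. Ring order: A then B (step 4, serving both decalins), then the central cyclohexene (step 18).

Key step: step 4

Remark: (2E,6E)-farnesyl acetate is assumed to be bought as the single isomer; labdane locants are used for both halves (alcohol half primed; C17 = methylene carbon on C8, C18 = equatorial 4α carbon, C19 = axial 4β methyl, C20 = methyl on C10), and the central cyclohexene is C12, C13, C14, C15, C15', C14'.

## Route

Step 1
Reactants: 1 (2E,6E)-farnesyl acetate
Product: 2 (2E,6E,10E)-12-hydroxyfarnesyl acetate
Conditions: SeO2 (0.3 equiv), t-BuOOH (70% in water, 3 equiv), salicylic acid (0.1 equiv), CH2Cl2, 0 °C to rt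
Reagents that add atoms: tert-butyl hydroperoxide, CC(C)(C)OO
Why: The SeO2/t-BuOOH allylic oxidation (ene reaction then [2,3]-sigmatropic shift) should hydroxylate the (E)-methyl of the terminal, most electron-rich trisubstituted alkene, the 2,3-alkene being deactivated by the allylic acetate, so the (10E)-allylic alcohol is expected.

Step 2
Reactants: 2 (2E,6E,10E)-12-hydroxyfarnesyl acetate
Product: 3 (2S,3S)-epoxy alcohol
Conditions: Ti(OiPr)4 (10 mol%), L-(+)-diethyl tartrate (12 mol%), t-BuOOH (anhydrous, 2 equiv), 4 Å molecular sieves, CH2Cl2, −20 °C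
Reagents that add atoms: tert-butyl hydroperoxide, CC(C)(C)OO
Why: The Katsuki–Sharpless asymmetric epoxidation of the (E)-allylic alcohol with L-(+)-diethyl tartrate should give the (2S,3S)-epoxy alcohol, which sets the future C3 carbinol centre (S) that steers the cascade, while the other two alkenes are not allylic alcohols and stay untouched.

Step 3
Reactants: 3 (2S,3S)-epoxy alcohol
Product: 4 epoxy silyl ether
Conditions: t-BuPh2SiCl (1.2 equiv), imidazole (2.5 equiv), DMF, 0 °C to rt
Reagents that add atoms: tert-butyl(chloro)diphenylsilane, CC(C)(C)[Si](Cl)(c1ccccc1)c1ccccc1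
Why: Imidazole-promoted silylation of the primary alcohol gives a bulky ether that is stable to the radical, basic and organometallic steps, masks C18 and later biases the C4 centre.

Step 4
Reactants: 4 epoxy silyl ether
Product: 6 3β-hydroxy decalin acetate, via titanium alkoxide 5 (not isolated)
Conditions: Cp2TiCl2 (2.5 equiv), Mn dust (8 equiv), degassed THF, rt, slow addition of 4 (high dilution); then 1 M HCl work-up
Reagents that add atoms: none
Why: Cp2TiCl (trivalent titanium, formed from Cp2TiCl2 and Mn) opens the epoxide by single-electron transfer at the C4–O bond to give the tertiary C4 radical with the titanium alkoxide on C3; this radical adds 6-endo-trig to C5 of the C5=C10 alkene (ring A, C4–C5), the new tertiary C10 radical adds 6-endo-trig to C9 of the C8=C9 alkene (ring B, C9–C10), and the tertiary C8 radical is captured by a second Cp2TiCl and loses a C17 hydrogen, leaving the 8(17)-methylene. The closest known reaction type is the titanocene-mediated radical cyclisation of epoxypolyprenes (Nugent–RajanBabu epoxide opening), as with epoxyfarnesyl acetate giving the 3β-hydroxy exo-methylene decalin. Both rings should close through a chair–chair array with the bulky C3–O–Ti group equatorial, so the (3S) centre from step 2 fixes C5 (H α) and C10 (CH3 β) as a trans-decalin and the (E) geometry of C8=C9 places C11 equatorial (9β), while at C4 the larger silyloxymethyl group should take the equatorial-like site (eclipsing C3–H and not C3–C2, away from the C10 methyl) and leave CH3 axial. The step needs endo closure, exo-methylene termination and C4 selectivity: attack at the less substituted alkene carbon to give tertiary radicals secures the first, hydrogen loss from the unhindered methyl the second and the size of the silyl ether the third, and the cascade stops at C8 because the chain ends at the C11 acetate.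

Step 5
Reactants: 6 3β-hydroxy decalin acetate
Product: 7 3-O-(imidazol-1-ylthiocarbonyl) decalin acetate
Conditions: 1,1'-thiocarbonyldiimidazole (3 equiv), DMAP (0.3 equiv), toluene, 90 °C
Reagents that add atoms: 1,1'-thiocarbonyldiimidazole, S=C(n1ccnc1)n1ccnc1
Why: Thioacylation of the equatorial secondary 3β-alcohol under neutral conditions gives the Barton–McCombie precursor and leaves the acetate and the silyl ether intact.

Step 6
Reactants: 7 3-O-(imidazol-1-ylthiocarbonyl) decalin acetate
Product: 8 3-deoxy decalin acetate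
Conditions: Bu3SnH (2 equiv), AIBN (0.2 equiv), toluene, 110 °C
Reagents that add atoms: none
Why: The Barton–McCombie radical deoxygenation removes the temporary C3 oxygen, the secondary C3 radical being reduced by Bu3SnH before it can reach the remote 8(17)-alkene, and no remaining stereocentre is touched.

Step 7
Reactants: 8 3-deoxy decalin acetate
Product: 9 C11 alcohol
Conditions: K2CO3 (0.5 equiv), MeOH, rt
Reagents that add atoms: none
Why: Base-catalysed transesterification with methanol cleaves the primary acetate, and the neopentyl silyl ether is stable to K2CO3 in MeOH.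

Step 8
Reactants: 9 C11 alcohol
Product: 10 C11 iodide
Conditions: I2 (1.5 equiv), PPh3 (1.5 equiv), imidazole (3 equiv), toluene/MeCN, 0 °C to 50 °C
Reagents that add atoms: iodine, II
Why: The Garegg–Samuelsson (Appel-type) iodination replaces the primary hydroxyl by SN2 at C11, which is not a stereocentre, without free acid that could move the exocyclic alkene.

Step 9
Reactants: 11 prop-2-yn-1-ol
Product: 13 (E)-3-iodo-2-methylprop-2-en-1-ol, via alkenylalane 12 (not isolated)
Conditions: AlMe3 (3 equiv), Cp2ZrCl2 (0.25 equiv), CH2Cl2, 0 °C to rt; then I2, THF, −30 °C to 0 °C; dilute HCl work-up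
Reagents that add atoms: trimethylaluminium, C[Al](C)C; iodine, II
Why: The Negishi zirconium-catalysed carboalumination adds CH3 and aluminium syn across the alkyne with the metal at the terminal carbon, and iodinolysis with retention gives the (E)-iodoalkene.

Step 10
Reactants: 13 (E)-3-iodo-2-methylprop-2-en-1-ol
Product: 14 (E)-3-iodo-2-methylprop-2-enal
Conditions: MnO2 (15 equiv), CH2Cl2, rt
Reagents that add atoms: none
Why: MnO2 oxidises the allylic alcohol selectively to the enal without isomerising the double bond.

Step 11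
Reactants: 14 (E)-3-iodo-2-methylprop-2-enal
Product: 15 (E)-1-iodo-2-methylbuta-1,3-diene
Conditions: Ph3PCH3Br (1.2 equiv), NaN(SiMe3)2 (1.15 equiv), THF, −78 °C to 0 °C; used as a solution
Reagents that add atoms: methyltriphenylphosphonium bromide, C[P+](c1ccccc1)(c1ccccc1)c1ccccc1.[Br-]
Why: Wittig methylenation of the aldehyde with the non-stabilised ylide gives the terminal diene and leaves the iodoalkene geometry untouched.

Step 12
Reactants: 10 C11 iodide
Product: 18 potassium C11 trifluoroborate, via alkyllithium 16 (not isolated), via lithium alkyltriisopropoxyborate 17 (not isolated)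
Conditions: t-BuLi (2.1 equiv), Et2O, −78 °C; B(OiPr)3 (3 equiv), −78 °C to rt; then KHF2 (4.5 M in water, 6 equiv), MeOH, 0 °C to rt; product taken up in acetone and precipitated
Reagents that add atoms: triisopropyl borate, CC(C)OB(OC(C)C)OC(C)C; potassium hydrogen difluoride, [K+].F.[F-]
Why: Lithium–iodine exchange (polar, so the homoallylic position does not rearrange), borylation of the primary alkyllithium to the borate and fluoride exchange with KHF2 should give an air-stable potassium alkyltrifluoroborate that can be stored and used for both fragment couplings, the neopentyl tert-butyldiphenylsilyl ether being stable to short contact with aqueous KHF2.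

Step 13
Reactants: 18 potassium C11 trifluoroborate; 15 (E)-1-iodo-2-methylbuta-1,3-diene
Product: 19 silyl-protected triene
Conditions: 15 (1.5 equiv), Pd(dppf)Cl2·CH2Cl2 (10 mol%; dppf = 1,1'-bis(diphenylphosphino)ferrocene), Cs2CO3 (3 equiv), toluene/H2O (3:1), 80 °C, sealed tube
Reagents that add atoms: none
Why: The Suzuki–Miyaura sp3–sp2 cross-coupling of a potassium primary alkyltrifluoroborate with an alkenyl halide under aqueous carbonate should transfer the C11 methylene from boron to palladium and couple with retention of the (E)-iodoalkene geometry, forming C11–C12 and the (12E)-diene, while the wide bite angle of dppf favours reductive elimination over β-hydride elimination.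

Step 14
Reactants: 19 silyl-protected triene
Product: 20 labda-8(17),12E,14-trien-18-ol
Conditions: Bu4NF (2 equiv), THF, rt to 45 °C; NH4Cl work-up
Reagents that add atoms: none
Why: Fluoride cleaves the silyl ether and frees the C18 alcohol, nothing else in the molecule being fluoride-labile.

Step 15
Reactants: 20 labda-8(17),12E,14-trien-18-ol
Product: 21 labda-8(17),12E,14-trien-18-al
Conditions: Dess–Martin periodinane (1.5 equiv), NaHCO3, CH2Cl2, 0 °C to rt
Reagents that add atoms: none
Why: The buffered Dess–Martin oxidation of the neopentyl primary alcohol is non-acidic and tolerates the diene and the exocyclic alkene.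

Step 16
Reactants: 21 labda-8(17),12E,14-trien-18-al
Product: 22 labda-8(17),12E,14-trien-18-oic acid
Conditions: NaClO2 (3 equiv), NaH2PO4 (3 equiv), 2-methyl-2-butene (20 equiv), t-BuOH/H2O, 0 °C to rt
Reagents that add atoms: sodium chlorite, [Na+].[O-]Cl=O
Why: The Pinnick oxidation converts the non-enolisable aldehyde to the acid while excess 2-methyl-2-butene scavenges HOCl, so the diene should be spared.

Step 17
Reactants: 22 labda-8(17),12E,14-trien-18-oic acid
Product: 23 2-(trimethylsilyl)ethyl ester
Conditions: 2-(trimethylsilyl)ethanol (1.5 equiv), PPh3 (1.5 equiv), diisopropyl azodicarboxylate (1.5 equiv, added last), THF, 0 °C to rt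
Reagents that add atoms: 2-(trimethylsilyl)ethanol, C[Si](C)(C)CCO
Why: The Mitsunobu esterification alkylates the hindered carboxylate at oxygen (SN2 on the activated primary alcohol), so the crowded C4 carbonyl need not be attacked, and the ester is later removed by fluoride together with the silyl ether.

Step 18
Reactants: 23 2-(trimethylsilyl)ethyl ester; 24 3-acryloyl-1,3-oxazolidin-2-one
Product: 25 Diels–Alder imide
Conditions: 24 (2 equiv), [Cu((S,S)-t-Bu-box)](SbF6)2 (10 mol%; (S,S)-t-Bu-box = 2,2'-(propane-2,2-diyl)bis[(4S)-4-tert-butyl-4,5-dihydrooxazole]), 4 Å molecular sieves, CH2Cl2, −20 °C to rt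
Reagents that add atoms: none
Why: In this bis(oxazoline)–copper-catalysed enantioselective Diels–Alder reaction the imide, held s-cis on square-planar divalent copper, should be attacked on its Cα-Re face (opposite the tert-butyl group) to give (14'S), the substituted (E)-terminus C12 of the diene bonds to Cα ("ortho" orientation, C15 to Cβ), and the endo transition state places the C11 and acyl substituents cis to give (12S).

Step 19
Reactants: 25 Diels–Alder imide
Product: 26 primary alcohol
Conditions: LiBH4 (1.5 equiv), MeOH (1.5 equiv), THF, 0 °C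
Reagents that add atoms: none
Why: LiBH4 reduces the activated N-acyl oxazolidinone to the primary alcohol much faster than the hindered C18 ester and releases oxazolidin-2-one.

Step 20
Reactants: 26 primary alcohol
Product: 27 cis aldehyde
Conditions: Dess–Martin periodinane (1.3 equiv), NaHCO3, CH2Cl2, 0 °C; used crude
Reagents that add atoms: none
Why: The buffered Dess–Martin oxidation gives the α-branched aldehyde under non-basic conditions that should not epimerise C14'.

Step 21
Reactants: 27 cis aldehyde
Product: 28 terminal alkyne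
Conditions: dimethyl (1-diazo-2-oxopropyl)phosphonate (1.5 equiv), K2CO3 (2 equiv), MeOH/THF, 0 °C to rt
Reagents that add atoms: dimethyl (1-diazo-2-oxopropyl)phosphonate, CC(=O)C(=[N+]=[N-])P(=O)(OC)OC
Why: The Seyferth–Gilbert homologation with the Ohira–Bestmann reagent (addition of the diazophosphonate, Horner–Wadsworth–Emmons-type elimination, 1,2-shift in the alkylidene carbene) converts the aldehyde to the terminal alkyne under mild base, adding C12'.

Step 22
Reactants: 28 terminal alkyne
Product: 30 (E)-alkenyl iodide, via alkenylalane 29 (not isolated)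
Conditions: AlMe3 (2.5 equiv), Cp2ZrCl2 (0.3 equiv), CH2Cl2, 0 °C to rt; then I2 (1.2 equiv), THF, −30 °C
Reagents that add atoms: trimethylaluminium, C[Al](C)C; iodine, II
Why: The Negishi zirconium-catalysed carboalumination adds CH3 to C13' and aluminium to C12' in a syn fashion and iodinolysis with retention gives the (E)-iodoalkene, while the 1,1-disubstituted and trisubstituted alkenes and the hindered ester should not react.

Step 23
Reactants: 30 (E)-alkenyl iodide; 18 potassium C11 trifluoroborate
Product: 31 protected target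
Conditions: 18 (1.5 equiv), Pd(dppf)Cl2·CH2Cl2 (10 mol%), Cs2CO3 (3 equiv), toluene/H2O (3:1), 80 °C
Reagents that add atoms: none
Why: A second Suzuki–Miyaura sp3–sp2 coupling with the same stored trifluoroborate should join C11' to C12' with retention of the (E)-alkene, the hindered C4 ester and both silicon groups being stable to aqueous carbonate and to the hydrated fluoride that the boron reagent releases.

Step 24
Reactants: 31 protected target
Product: 32 target CNP0316988.1
Conditions: Bu4NF (6 equiv), THF, rt to 45 °C; NH4Cl/citric acid work-up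
Reagents that add atoms: none
Why: Fluoride removes both silicon-based groups in one step, the silyl ether directly and the 2-(trimethylsilyl)ethyl ester by β-elimination, which frees the acid and the alcohol without touching any stereocentre.

## Compound list

1 | (2E,6E)-farnesyl acetate, (2E,6E)-3,7,11-trimethyldodeca-2,6,10-trien-1-yl acetate | CC(C)=CCC/C(C)=C/CC/C(C)=C/COC(C)=O | starting material
2 | (2E,6E,10E)-12-hydroxy-3,7,11-trimethyldodeca-2,6,10-trien-1-yl acetate | OC/C(C)=C/CC/C(C)=C/CC/C(C)=C/COC(C)=O | intermediate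
3 | (2E,6E)-9-[(2S,3S)-3-(hydroxymethyl)-3-methyloxiran-2-yl]-3,7-dimethylnona-2,6-dien-1-yl acetate | OC[C@]1(C)O[C@H]1CC/C(C)=C/CC/C(C)=C/COC(C)=O | intermediate
4 | tert-butyldiphenylsilyl ether of 3 ((2S,3S)-epoxide, 2E,6E) | CC(C)(C)[Si](c1ccccc1)(c1ccccc1)OC[C@]1(C)O[C@H]1CC/C(C)=C/CC/C(C)=C/COC(C)=O | intermediate
5 | titanium alkoxide of 6 (Cp2Ti(Cl) on the C3 oxygen) | C=C1CC[C@@H]2[C@](C)(CC[C@H](O[Ti](Cl)(C3C=CC=C3)C3C=CC=C3)[C@@]2(C)CO[Si](c3ccccc3)(c3ccccc3)C(C)(C)C)[C@H]1COC(C)=O | intermediate
6 | trans-decalin with 3β-OH (3S), 4α-CH2OSi(t-Bu)Ph2 (C18), 4β-CH3, 5α-H, 10β-CH3, 8(17)-methylene, 9β-CH2OAc | C=C1CC[C@@H]2[C@](C)(CC[C@H](O)[C@@]2(C)CO[Si](c3ccccc3)(c3ccccc3)C(C)(C)C)[C@H]1COC(C)=O | intermediate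
7 | 3-O-(imidazol-1-ylthiocarbonyl) derivative of 6 | C=C1CC[C@@H]2[C@](C)(CC[C@H](OC(=S)n3ccnc3)[C@@]2(C)CO[Si](c3ccccc3)(c3ccccc3)C(C)(C)C)[C@H]1COC(C)=O | intermediate
8 | 3-deoxy decalin acetate (4α-CH2OSi(t-Bu)Ph2, 4β-CH3, 5α-H, 10β-CH3, 8(17)-methylene, 9β-CH2OAc) | C=C1CC[C@@H]2[C@](C)(CCC[C@@]2(C)CO[Si](c3ccccc3)(c3ccccc3)C(C)(C)C)[C@H]1COC(C)=O | intermediate
9 | C11 alcohol (as 8, 9β-CH2OH) | C=C1CC[C@@H]2[C@](C)(CCC[C@@]2(C)CO[Si](c3ccccc3)(c3ccccc3)C(C)(C)C)[C@H]1CO | intermediate
10 | C11 iodide (as 8, 9β-CH2I) | C=C1CC[C@@H]2[C@](C)(CCC[C@@]2(C)CO[Si](c3ccccc3)(c3ccccc3)C(C)(C)C)[C@H]1CI | intermediate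
11 | prop-2-yn-1-ol | C#CCO | starting material
12 | (E)-alkenylalane, dimethylaluminium alkoxide of (E)-3-(dimethylalumanyl)-2-methylprop-2-en-1-ol | C[Al](C)OC/C(C)=C/[Al](C)C | intermediate
13 | (E)-3-iodo-2-methylprop-2-en-1-ol | OC/C(C)=C/I | intermediate
14 | (E)-3-iodo-2-methylprop-2-enal | O=C/C(C)=C/I | intermediate
15 | (E)-1-iodo-2-methylbuta-1,3-diene | C=C/C(C)=C/I | intermediate
16 | C11 alkyllithium from 10 | C=C1CC[C@@H]2[C@](C)(CCC[C@@]2(C)CO[Si](c3ccccc3)(c3ccccc3)C(C)(C)C)[C@H]1C[Li] | intermediate
17 | lithium C11-alkyl(triisopropoxy)borate | C=C1CC[C@@H]2[C@](C)(CCC[C@@]2(C)CO[Si](c3ccccc3)(c3ccccc3)C(C)(C)C)[C@H]1C[B-](OC(C)C)(OC(C)C)OC(C)C.[Li+] | intermediate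
18 | potassium C11-alkyltrifluoroborate (as 8, 9β-CH2BF3K) | C=C1CC[C@@H]2[C@](C)(CCC[C@@]2(C)CO[Si](c3ccccc3)(c3ccccc3)C(C)(C)C)[C@H]1C[B-](F)(F)F.[K+] | intermediate
19 | 18-(tert-butyldiphenylsilyloxy)labda-8(17),12E,14-triene (4β-CH3, 5α-H, 9α-H, 10β-CH3) | C=C1CC[C@@H]2[C@](C)(CCC[C@@]2(C)CO[Si](c3ccccc3)(c3ccccc3)C(C)(C)C)[C@H]1C/C=C(\C)C=C | intermediate
20 | labda-8(17),12E,14-trien-18-ol | C=C1CC[C@@H]2[C@](C)(CCC[C@@]2(C)CO)[C@H]1C/C=C(\C)C=C | intermediate
21 | labda-8(17),12E,14-trien-18-al | C=C1CC[C@@H]2[C@](C)(CCC[C@@]2(C)C=O)[C@H]1C/C=C(\C)C=C | intermediate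
22 | labda-8(17),12E,14-trien-18-oic acid | C=C1CC[C@@H]2[C@](C)(CCC[C@@]2(C)C(=O)O)[C@H]1C/C=C(\C)C=C | intermediate
23 | 2-(trimethylsilyl)ethyl labda-8(17),12E,14-trien-18-oate | C=C1CC[C@@H]2[C@](C)(CCC[C@@]2(C)C(=O)OCC[Si](C)(C)C)[C@H]1C/C=C(\C)C=C | intermediate
24 | 3-acryloyl-1,3-oxazolidin-2-one | C=CC(=O)N1CCOC1=O | starting material
25 | Diels–Alder imide: cyclohexene with (12S)-C12 carrying C11H2 of the decalin ester, C13(CH3)=C14, and (14'S)-C14' carrying the C(=O)-oxazolidinone, the two substituents cis | C=C1CC[C@@H]2[C@](C)(CCC[C@@]2(C)C(=O)OCC[Si](C)(C)C)[C@H]1C[C@@H]1C(C)=CCC[C@@H]1C(=O)N1CCOC1=O | intermediate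
26 | primary alcohol (as 25, C14'–CH2OH; 12S,14'S) | C=C1CC[C@@H]2[C@](C)(CCC[C@@]2(C)C(=O)OCC[Si](C)(C)C)[C@H]1C[C@@H]1C(C)=CCC[C@@H]1CO | intermediate
27 | cis aldehyde (as 25, C14'–CHO; 12S,14'S) | C=C1CC[C@@H]2[C@](C)(CCC[C@@]2(C)C(=O)OCC[Si](C)(C)C)[C@H]1C[C@@H]1C(C)=CCC[C@@H]1C=O | intermediate
28 | terminal alkyne (as 25, C14'–C≡CH; 12S,14'S) | C=C1CC[C@@H]2[C@](C)(CCC[C@@]2(C)C(=O)OCC[Si](C)(C)C)[C@H]1C[C@@H]1C(C)=CCC[C@@H]1C#C | intermediate
29 | (E)-alkenylalane (C14'–C(CH3)=CH–AlMe2) | C=C1CC[C@@H]2[C@](C)(CCC[C@@]2(C)C(=O)OCC[Si](C)(C)C)[C@H]1C[C@@H]1C(C)=CCC[C@@H]1/C(C)=C/[Al](C)C | intermediate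
30 | (E)-alkenyl iodide (C14'–C(CH3)=CH–I; 12S,14'S) | C=C1CC[C@@H]2[C@](C)(CCC[C@@]2(C)C(=O)OCC[Si](C)(C)C)[C@H]1C[C@@H]1C(C)=CCC[C@@H]1/C(C)=C/I | intermediate
31 | protected target (C18 2-(trimethylsilyl)ethyl ester, C18' tert-butyldiphenylsilyl ether; 12S,14'S,12'E) | C=C1CC[C@@H]2[C@](C)(CCC[C@@]2(C)C(=O)OCC[Si](C)(C)C)[C@H]1C[C@@H]1C(C)=CCC[C@@H]1/C(C)=C/C[C@H]1C(=C)CC[C@H]2[C@](C)(CO[Si](c3ccccc3)(c3ccccc3)C(C)(C)C)CCC[C@]12C | intermediate
32 | CNP0316988.1 | C=C1CC[C@@H]2[C@](C)(CCC[C@@]2(C)C(=O)O)[C@H]1C[C@@H]1C(C)=CCC[C@@H]1/C(C)=C/C[C@H]1C(=C)CC[C@H]2[C@](C)(CO)CCC[C@]12C | target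

## Step count and risks

Total steps: 24. Longest linear sequence: 21 steps (steps 1–8, step 12, then steps 13–24); steps 9–11 form a three-step side branch.

Steps most likely to fail:

1. Step 4 (key cascade). What may go wrong: rotation about C3–C4 in the radical is free, so the preference for the equatorial silyloxymethyl group at C4 may be too small; the C4 radical may also be reduced or undergo β-elimination before ring A closes. The fallback changes from the radical to the cationic manifold. It sets out from 4 and returns at 8. Treatment of 4 with MeAlCl2 in CH2Cl2 at −78 °C should open the epoxide in concert with attack of C5=C10 (anti, hence stereospecific at C4, the (E)-derived silyloxymethyl group ending equatorial). The C8 cation is captured by the neighbouring acetate carbonyl, and aqueous work-up should give the 3β,8α-diol 11-acetate F1. Selective thioacylation of the secondary C3 hydroxyl (1,1'-thiocarbonyldiimidazole, DMAP) gives the 3-O-(imidazol-1-ylthiocarbonyl) derivative F2, and Bu3SnH/AIBN gives the 8α-hydroxy acetate F3. Dehydration of this equatorial tertiary alcohol with POCl3 in pyridine, where only the C17 hydrogens can become anti-periplanar to the leaving group, should give the 8(17)-methylene compound 8.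

2. Step 18 (Diels–Alder). What may go wrong: incomplete endo/exo and regiochemical discrimination with the 1,2-disubstituted diene under the catalyst, or erosion of facial control by the remote decalin. The fallback replaces the chiral catalyst by a covalently bound auxiliary. It sets out from 23 and returns at 26. (R)-3-Acryloyl-4-benzyl-1,3-oxazolidin-2-one F4 is made from commercial (R)-4-benzyl-1,3-oxazolidin-2-one with n-BuLi and acryloyl chloride. With Et2AlCl (1.4 equiv per imide, CH2Cl2, −78 °C) its chelated s-cis form should react with 23 on the Cα-Re face, opposite the benzyl group, through a strongly endo transition state to give adduct F5. LiBH4 then removes the auxiliary and gives alcohol 26.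

3. Step 23 (second fragment coupling; the same concern applies to step 13). What may go wrong: slow boron-to-palladium transfer of the β-branched primary alkyl group, so that protodeboronation of 18, reduction of the alkenyl iodide or β-hydride elimination from the alkylpalladium species competes. The fallback changes the nucleophile from boron to zinc. It sets out from 10 (coupling partner 30) and returns at 31. Iodide 10 is converted by lithium–iodine exchange with t-BuLi (2.1 equiv, Et2O, −78 °C) into alkyllithium 16, and ZnCl2 in THF should then give the C11 alkylzinc chloride F6. With Pd(dppf)Cl2 in THF at rt to 40 °C this more reactive nucleophile should couple with 30 in a Negishi sp3–sp2 coupling, with retention of the (E)-alkene, to give 31.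

## Further compounds

F1 | step 4 | 3β,8α-dihydroxy decalin 11-acetate (8β-CH3, 4α-CH2OSi(t-Bu)Ph2, 4β-CH3, 5α-H, 10β-CH3, 9β-CH2OAc) | C[C@@]1(O)CC[C@@H]2[C@](C)(CC[C@H](O)[C@@]2(C)CO[Si](c3ccccc3)(c3ccccc3)C(C)(C)C)[C@H]1COC(C)=O
F2 | step 4 | 3-O-(imidazol-1-ylthiocarbonyl) derivative of F1 | C[C@@]1(O)CC[C@@H]2[C@](C)(CC[C@H](OC(=S)n3ccnc3)[C@@]2(C)CO[Si](c3ccccc3)(c3ccccc3)C(C)(C)C)[C@H]1COC(C)=O
F3 | step 4 | 8α-hydroxy 3-deoxy decalin 11-acetate | C[C@@]1(O)CC[C@@H]2[C@](C)(CCC[C@@]2(C)CO[Si](c3ccccc3)(c3ccccc3)C(C)(C)C)[C@H]1COC(C)=O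
F4 | step 18 | (R)-3-acryloyl-4-benzyl-1,3-oxazolidin-2-one | C=CC(=O)N1[C@H](Cc2ccccc2)COC1=O
F5 | step 18 | Diels–Alder adduct carrying the (R)-4-benzyl-oxazolidinone auxiliary (12S,14'S, cis) | C=C1CC[C@@H]2[C@](C)(CCC[C@@]2(C)C(=O)OCC[Si](C)(C)C)[C@H]1C[C@@H]1C(C)=CCC[C@@H]1C(=O)N1[C@H](Cc2ccccc2)COC1=O
F6 | step 23 | C11 alkylzinc chloride (as 8, 9β-CH2ZnCl) | C=C1CC[C@@H]2[C@](C)(CCC[C@@]2(C)CO[Si](c3ccccc3)(c3ccccc3)C(C)(C)C)[C@H]1C[Zn]Cl
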